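**Retrosynthetic overview**

1. The 21 phenols are unmasked last (benzyl ethers). Both 4β→8 interflavan bonds are cut to one C4-activated epicatechin gallate (17) and one C8-nucleophilic epicatechin gallate (15), and both come from tetra-O-benzyl-(−)-epicatechin 13.
2. 13 comes from racemic flavan-3-one 12 by asymmetric hydrogenation with dynamic kinetic resolution, which sets C2 and C3 (cis) together. 12 comes from enol pivalate 11.
3. Ring C of every unit, the terminal one included, is closed in step 7 by joining O1 to C8a. In one flask phenacyl pivalate 9 is C-benzylated by benzylic bromide 6 (C3–C4), then the enolate oxygen is arylated under copper catalysis (O1–C8a).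
4. Enabling feature: O1 sits on C2, which carries ring B and adjoins the oxygenated C3, so at the C2-ketone level O1 is an enolate oxygen and C3 its only enolisable carbon. C8a of ring A is meta to O5 and O7 and ortho to C4a (which bears the C4 methylene), so it can be an undeactivated aryl bromide, while C8 stays free as the later nucleophilic site.
5. Ring order: rings A and B are bought as arenes; ring C is made in step 7 (one batch serves all three units); the chain is then grown lower unit → middle unit → upper unit.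

Key step: step 7

Assumption: in step 9 the catalyst enantiomer is written as expected, by analogy with 2-arylcycloalkanones, to give the (2R,3R) alcohol; if the sense of induction on this ketone is opposite, the mirror-image catalyst is used.

**Route**

Step 1
Reactants: 1 5-bromoresorcinol
Product: 2 1-bromo-3,5-bis(benzyloxy)benzene
Conditions: BnBr (2.2 equiv), K2CO3, DMF, 60 °C
Reagents that add atoms: benzyl bromide, BrCc1ccccc1
Why: Williamson ether synthesis; both phenoxides are alkylated by the benzylic bromide and no stereocentre is involved.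

Step 2
Reactants: 2 1-bromo-3,5-bis(benzyloxy)benzene
Product: 4 2-bromo-4,6-bis(benzyloxy)benzaldehyde, via aryl iminium chloride 3 (not isolated)
Conditions: POCl3 (1.5 equiv), DMF, 0 to 70 °C; then ice/H2O
Reagents that add atoms: N,N-dimethylformamide, CN(C)C=O; water, O
Why: Vilsmeier–Haack formylation; the chloroiminium ion should attack the position ortho to bromine (para to one benzyloxy, ortho to the other) in preference to the more crowded position between the two benzyloxy groups, as is usual for 5-substituted resorcinol diethers.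

Step 3
Reactants: 4 2-bromo-4,6-bis(benzyloxy)benzaldehyde
Product: 5 [2-bromo-4,6-bis(benzyloxy)phenyl]methanol
Conditions: NaBH4, MeOH/THF, 0 °C
Reagents that add atoms: none
Why: Borohydride reduction of an aryl aldehyde; the aryl bromide and benzyl ethers are inert.

Step 4
Reactants: 5 [2-bromo-4,6-bis(benzyloxy)phenyl]methanol
Product: 6 1,5-bis(benzyloxy)-3-bromo-2-(bromomethyl)benzene
Conditions: PBr3 (0.4 equiv), Et2O, 0 °C; cold aqueous wash, used at once
Reagents that add atoms: phosphorus tribromide, BrP(Br)Br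
Why: Bromination of a benzylic alcohol through its phosphite ester (SN2); the electron-rich benzylic bromide ionises easily and is therefore not stored.

Step 5
Reactants: 7 2-chloro-1-(3,4-dihydroxyphenyl)ethanone
Product: 8 2-(3,4-dihydroxyphenyl)-2-oxoethyl pivalate
Conditions: KO2CC(CH3)3 (1.2 equiv), pivalic acid (1 equiv), DMF, 25 °C
Reagents that add atoms: potassium pivalate, CC(C)(C)C(=O)[O-].[K+]
Why: SN2 displacement of the activated phenacyl chloride by carboxylate; the pivalic acid buffer keeps the catechol protonated so that it does not compete as a nucleophile.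

Step 6
Reactants: 8 2-(3,4-dihydroxyphenyl)-2-oxoethyl pivalate
Product: 9 2-[3,4-bis(benzyloxy)phenyl]-2-oxoethyl pivalate
Conditions: BnBr (2.2 equiv), K2CO3, DMF, 25 °C
Reagents that add atoms: benzyl bromide, BrCc1ccccc1
Why: Williamson ether synthesis on the two phenols; K2CO3 at room temperature is too weak to enolise the ketone, so the α-carbon is untouched.

Step 7
Reactants: 6 1,5-bis(benzyloxy)-3-bromo-2-(bromomethyl)benzene; 9 2-[3,4-bis(benzyloxy)phenyl]-2-oxoethyl pivalate
Product: 11 5,7-bis(benzyloxy)-2-[3,4-bis(benzyloxy)phenyl]-4H-chromen-3-yl pivalate, via bromo ketone 10 (not isolated)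
Conditions: 9, LiN(SiMe3)2 (1.05 equiv), THF, −78 °C; 6, −78 to 0 °C; then in the same flask CuI (10 mol %), 1,10-phenanthroline (20 mol %), Cs2CO3 (2 equiv), DMF (THF removed), 100 °C, argon
Reagents that add atoms: none
Why: The lithium enolate of 9 is C-benzylated by the benzylic bromide of 6 (SN2, the aryl bromide is inert without copper) to form C3–C4 and bromo ketone 10; Cs2CO3 then re-enolises 10 at C3, its only α-hydrogen, and the monovalent copper enolate undergoes oxidative addition into C8a–Br and C–O reductive elimination to form O1–C8a. The closest known reactions are the copper-catalysed domino C-benzylation/enolate O-arylation of 2-bromobenzyl bromides with 1,3-dicarbonyl compounds to 4H-chromenes and the Ullmann-type O-arylation of ketone enolates to benzofurans. Ring C is closed as a six-membered ring by intramolecular O-arylation, exo with respect to ring A and with the enolate C2=C3 bond inside the new ring. No stereocentre is created, because C3 of 10 is planarised; C2 and C3 are set together in step 9. The step needs O- over C-arylation, discrimination of the two bromides and an intact ester: C-arylation would require a four-membered ring, the two C–Br bonds are separated by temperature and by the need for copper, and the pivalate has no α-hydrogen and is hindered toward acyl transfer. Only the enolate isomer with O1 syn to C4 can cyclise, and the isomers should equilibrate under carbonate.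

Step 8
Reactants: 11 5,7-bis(benzyloxy)-2-[3,4-bis(benzyloxy)phenyl]-4H-chromen-3-yl pivalate
Product: 12 racemic 5,7-bis(benzyloxy)-2-[3,4-bis(benzyloxy)phenyl]chroman-3-one
Conditions: K2CO3 (0.2 equiv), MeOH/THF, 0 to 25 °C, argon; AcOH quench; used directly
Reagents that add atoms: none
Why: Base-catalysed transesterification of the activated enol ester releases the enol, which tautomerises to the ketone; C2 forms as a racemate on purpose, because step 9 resolves it dynamically.

Step 9
Reactants: 12 racemic 5,7-bis(benzyloxy)-2-[3,4-bis(benzyloxy)phenyl]chroman-3-one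
Product: 13 (2R,3R)-5,7-bis(benzyloxy)-2-[3,4-bis(benzyloxy)phenyl]chroman-3-ol
Conditions: RuCl2[(R)-Xyl-SDP][(S,S)-DPEN] (1 mol %), KOtBu (0.2 equiv), H2 (20 atm), i-PrOH/toluene, 25 °C
Reagents that add atoms: none
Why: Noyori asymmetric hydrogenation with dynamic kinetic resolution; the base should racemise C2 (flanked by O1, ring B and the carbonyl) through the enolate faster than reduction, the catalyst should select the (2R) ketone, and hydride adds to C3 anti to the C2 aryl group to give the 2,3-cis alcohol.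

Step 10
Reactants: 13 (2R,3R)-5,7-bis(benzyloxy)-2-[3,4-bis(benzyloxy)phenyl]chroman-3-ol; 14 3,4,5-tris(benzyloxy)benzoic acid
Product: 15 (2R,3R)-5,7-bis(benzyloxy)-2-[3,4-bis(benzyloxy)phenyl]chroman-3-yl 3,4,5-tris(benzyloxy)benzoate
Conditions: DCC (1.5 equiv), DMAP (0.2 equiv), CH2Cl2, 25 °C
Reagents that add atoms: none
Why: Steglich esterification of the secondary C3 alcohol; no stereocentre is touched.

Step 11
Reactants: 13 (2R,3R)-5,7-bis(benzyloxy)-2-[3,4-bis(benzyloxy)phenyl]chroman-3-ol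
Product: 16 (2R,3R,4S)-5,7-bis(benzyloxy)-2-[3,4-bis(benzyloxy)phenyl]-4-(2-ethoxyethoxy)chroman-3-ol
Conditions: DDQ (2 equiv), 2-ethoxyethanol (4 equiv), CH2Cl2, 25 °C
Reagents that add atoms: 2-ethoxyethanol, CCOCCO
Why: DDQ benzylic oxidation; hydride abstraction at C4 gives a cation stabilised by the 5,7-dialkoxy ring A, and the alcohol should add on the β face, anti to the C3 hydroxyl and the C2 aryl group (3,4-trans).

Step 12
Reactants: 16 (2R,3R,4S)-5,7-bis(benzyloxy)-2-[3,4-bis(benzyloxy)phenyl]-4-(2-ethoxyethoxy)chroman-3-ol; 14 3,4,5-tris(benzyloxy)benzoic acid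
Product: 17 (2R,3R,4S)-5,7-bis(benzyloxy)-2-[3,4-bis(benzyloxy)phenyl]-4-(2-ethoxyethoxy)chroman-3-yl 3,4,5-tris(benzyloxy)benzoate
Conditions: DCC (2 equiv), DMAP (0.5 equiv), CH2Cl2, 25 °C
Reagents that add atoms: none
Why: Steglich esterification; the C4 acetal-type ether is stable to these neutral conditions.

Step 13
Reactants: 17 C4-activated epicatechin gallate (electrophile); 15 epicatechin gallate (nucleophile, 4 equiv, excess recovered)
Product: 18 tetradeca-O-benzyl epicatechin 3-O-gallate-(4β→8)-epicatechin 3-O-gallate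
Conditions: Me3SiOTf (0.2 equiv), 4 Å molecular sieves, CH2Cl2, −78 to −40 °C
Reagents that add atoms: none
Why: Lewis-acid-mediated Friedel–Crafts alkylation by the flavan-4-yl cation; C8 of 15 should react in preference to C6, and attack on the β face, anti to the C3 ester (which can also shield the α face as a dioxolenium ion) and to the C2 aryl group, sets the new C4 centre 3,4-trans.

Step 14
Reactants: 17 C4-activated epicatechin gallate (electrophile); 18 protected dimer (nucleophile, 2 equiv, excess recovered)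
Product: 19 henicosa-O-benzyl procyanidin C1 3,3',3''-tri-O-gallate
Conditions: Me3SiOTf (0.2 equiv), 4 Å molecular sieves, CH2Cl2, −78 to −40 °C
Reagents that add atoms: none
Why: Second Friedel–Crafts alkylation by the flavan-4-yl cation; the only unsubstituted C8 of 18 (on its upper unit) should be the most nucleophilic site, and the new C4 centre is again set 3,4-trans by β-face attack.

Step 15
Reactants: 19 henicosa-O-benzyl procyanidin C1 3,3',3''-tri-O-gallate
Product: 20 procyanidin C1 3,3',3''-tri-O-gallate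
Conditions: H2 (1 atm), Pd(OH)2/C, THF/MeOH/H2O, 25 °C; filtration, lyophilisation
Reagents that add atoms: none
Why: Catalytic hydrogenolysis of all 21 benzyl ethers under neutral conditions; the gallate esters, the interflavan bonds and all stereocentres should survive.

**Compound list**

1 | 5-bromoresorcinol (5-bromobenzene-1,3-diol) | Oc1cc(O)cc(Br)c1 | starting material
2 | 1-bromo-3,5-bis(benzyloxy)benzene | Brc1cc(OCc2ccccc2)cc(OCc2ccccc2)c1 | intermediate
3 | N-{[2-bromo-4,6-bis(benzyloxy)phenyl]methylidene}-N-methylmethanaminium chloride | C[N+](C)=Cc1c(Br)cc(OCc2ccccc2)cc1OCc1ccccc1.[Cl-] | intermediate (not isolated)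
4 | 2-bromo-4,6-bis(benzyloxy)benzaldehyde | O=Cc1c(Br)cc(OCc2ccccc2)cc1OCc1ccccc1 | intermediate
5 | [2-bromo-4,6-bis(benzyloxy)phenyl]methanol | OCc1c(Br)cc(OCc2ccccc2)cc1OCc1ccccc1 | intermediate
6 | 1,5-bis(benzyloxy)-3-bromo-2-(bromomethyl)benzene | BrCc1c(Br)cc(OCc2ccccc2)cc1OCc1ccccc1 | intermediate
7 | 2-chloro-1-(3,4-dihydroxyphenyl)ethanone | O=C(CCl)c1ccc(O)c(O)c1 | starting material
8 | 2-(3,4-dihydroxyphenyl)-2-oxoethyl pivalate | CC(C)(C)C(=O)OCC(=O)c1ccc(O)c(O)c1 | intermediate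
9 | 2-[3,4-bis(benzyloxy)phenyl]-2-oxoethyl pivalate | CC(C)(C)C(=O)OCC(=O)c1ccc(OCc2ccccc2)c(OCc2ccccc2)c1 | intermediate
10 | racemic 1-[2-bromo-4,6-bis(benzyloxy)phenyl]-3-[3,4-bis(benzyloxy)phenyl]-3-oxopropan-2-yl pivalate | CC(C)(C)C(=O)OC(Cc1c(Br)cc(OCc2ccccc2)cc1OCc1ccccc1)C(=O)c1ccc(OCc2ccccc2)c(OCc2ccccc2)c1 | intermediate (not isolated)
11 | 5,7-bis(benzyloxy)-2-[3,4-bis(benzyloxy)phenyl]-4H-chromen-3-yl pivalate | CC(C)(C)C(=O)OC1=C(c2ccc(OCc3ccccc3)c(OCc3ccccc3)c2)Oc2cc(OCc3ccccc3)cc(OCc3ccccc3)c2C1 | intermediate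
12 | racemic 5,7-bis(benzyloxy)-2-[3,4-bis(benzyloxy)phenyl]chroman-3-one | O=C1Cc2c(OCc3ccccc3)cc(OCc3ccccc3)cc2OC1c1ccc(OCc2ccccc2)c(OCc2ccccc2)c1 | intermediate
13 | (2R,3R)-5,7-bis(benzyloxy)-2-[3,4-bis(benzyloxy)phenyl]chroman-3-ol (tetra-O-benzyl-(−)-epicatechin) | C1c2c(OCc5ccccc5)cc(OCc5ccccc5)cc2O[C@H](c2ccc(OCc5ccccc5)c(OCc5ccccc5)c2)[C@@H]1O | intermediate
14 | 3,4,5-tris(benzyloxy)benzoic acid | OC(=O)c1cc(OCc2ccccc2)c(OCc2ccccc2)c(OCc2ccccc2)c1 | starting material
15 | (2R,3R)-5,7-bis(benzyloxy)-2-[3,4-bis(benzyloxy)phenyl]chroman-3-yl 3,4,5-tris(benzyloxy)benzoate | C1c2c(OCc5ccccc5)cc(OCc5ccccc5)cc2O[C@H](c2ccc(OCc5ccccc5)c(OCc5ccccc5)c2)[C@@H]1OC(=O)c1cc(OCc5ccccc5)c(OCc5ccccc5)c(OCc5ccccc5)c1 | intermediate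
16 | (2R,3R,4S)-5,7-bis(benzyloxy)-2-[3,4-bis(benzyloxy)phenyl]-4-(2-ethoxyethoxy)chroman-3-ol (ether on the β face, trans to the C3 hydroxyl) | CCOCCO[C@H]1c2c(OCc5ccccc5)cc(OCc5ccccc5)cc2O[C@H](c2ccc(OCc5ccccc5)c(OCc5ccccc5)c2)[C@@H]1O | intermediate
17 | (2R,3R,4S)-5,7-bis(benzyloxy)-2-[3,4-bis(benzyloxy)phenyl]-4-(2-ethoxyethoxy)chroman-3-yl 3,4,5-tris(benzyloxy)benzoate | CCOCCO[C@H]1c2c(OCc5ccccc5)cc(OCc5ccccc5)cc2O[C@H](c2ccc(OCc5ccccc5)c(OCc5ccccc5)c2)[C@@H]1OC(=O)c1cc(OCc5ccccc5)c(OCc5ccccc5)c(OCc5ccccc5)c1 | intermediate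
18 | tetradeca-O-benzyl epicatechin 3-O-gallate-(4β→8)-epicatechin 3-O-gallate (both units 2R,3R; interflavan bond 3,4-trans; all 14 phenols benzylated) | O=C(O[C@@H]1[C@@H](c2c(OCc5ccccc5)cc(OCc5ccccc5)c3c2O[C@H](c2ccc(OCc5ccccc5)c(OCc5ccccc5)c2)[C@H](OC(=O)c2cc(OCc5ccccc5)c(OCc5ccccc5)c(OCc5ccccc5)c2)C3)c2c(OCc5ccccc5)cc(OCc5ccccc5)cc2O[C@@H]1c1ccc(OCc5ccccc5)c(OCc5ccccc5)c1)c1cc(OCc5ccccc5)c(OCc5ccccc5)c(OCc5ccccc5)c1 | intermediate
19 | henicosa-O-benzyl procyanidin C1 3,3',3''-tri-O-gallate (three 2R,3R units; two 4β→8 bonds, each 3,4-trans; all 21 phenols benzylated) | O=C(O[C@@H]1[C@@H](c2c(OCc5ccccc5)cc(OCc5ccccc5)c3c2O[C@H](c2ccc(OCc5ccccc5)c(OCc5ccccc5)c2)[C@H](OC(=O)c2cc(OCc5ccccc5)c(OCc5ccccc5)c(OCc5ccccc5)c2)C3)c2c(OCc5ccccc5)cc(OCc5ccccc5)c([C@H]3c4c(OCc5ccccc5)cc(OCc5ccccc5)cc4O[C@H](c4ccc(OCc5ccccc5)c(OCc5ccccc5)c4)[C@@H]3OC(=O)c3cc(OCc5ccccc5)c(OCc5ccccc5)c(OCc5ccccc5)c3)c2O[C@@H]1c1ccc(OCc5ccccc5)c(OCc5ccccc5)c1)c1cc(OCc5ccccc5)c(OCc5ccccc5)c(OCc5ccccc5)c1 | intermediate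
20 | procyanidin C1 3,3',3''-tri-O-gallate | O=C(O[C@@H]1[C@@H](c2c(O)cc(O)c3c2O[C@H](c2ccc(O)c(O)c2)[C@H](OC(=O)c2cc(O)c(O)c(O)c2)C3)c2c(O)cc(O)c([C@H]3c4c(O)cc(O)cc4O[C@H](c4ccc(O)c(O)c4)[C@@H]3OC(=O)c3cc(O)c(O)c(O)c3)c2O[C@@H]1c1ccc(O)c(O)c1)c1cc(O)c(O)c(O)c1 | target

**Step count and risks**

Total step count: 15. Longest linear sequence: 12 steps (1, 2, 3, 4, 7, 8, 9, 11, 12, 13, 14, 15).

Steps most likely to fail:

Step 7. The enolate may be diverted before the ring closes: the pivaloyl group could shift from O3 to the enolate oxygen, the first stage could give O- instead of C-benzylation, or oxidative addition into the aryl bromide could be too slow. The fallback removes the C3 oxygen from the cyclisation and adds it afterwards. It sets out from 6. The lithium enolate of commercial 1-[3,4-bis(benzyloxy)phenyl]ethanone (LiN(i-Pr)2, THF, −78 °C) is alkylated with 6 to the dihydrochalcone 3-[2-bromo-4,6-bis(benzyloxy)phenyl]-1-[3,4-bis(benzyloxy)phenyl]propan-1-one F1. Intramolecular enolate O-arylation under zerovalent palladium catalysis (Pd2(dba)3, DPEphos, NaOtBu, toluene, 100 °C) closes the same O1–C8a bond and gives 5,7-bis(benzyloxy)-2-[3,4-bis(benzyloxy)phenyl]-4H-chromene F2. Hydroboration–oxidation (BH3·THF, then NaOH/H2O2) puts boron and then hydroxyl on C3, giving racemic trans-5,7-bis(benzyloxy)-2-[3,4-bis(benzyloxy)phenyl]chroman-3-ol F3. Dess–Martin oxidation of F3 comes back to the route at ketone 12.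

Step 9. If racemisation at C2 is slower than reduction, or the catalyst discriminates the ketone faces poorly, enantio- and diastereocontrol would be lost. The fallback is substrate-controlled reduction followed by classical resolution. It sets out from 12. LiBH(s-Bu)3 (THF, −78 °C) delivers hydride anti to the C2 aryl group and gives racemic cis-5,7-bis(benzyloxy)-2-[3,4-bis(benzyloxy)phenyl]chroman-3-ol F4. Steglich esterification with (S)-2-methoxy-2-phenylacetic acid gives two diastereomeric esters, the (2R,3R)-chroman-3-yl (S)-2-methoxy-2-phenylacetate F5 and the (2S,3S)-chroman-3-yl (S)-2-methoxy-2-phenylacetate F6, which are separated by chromatography or crystallisation. Methanolysis of F5 (K2CO3, MeOH/THF) comes back to the route at 13.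

Step 14. The flavan-4-yl cation may also attack a C6 position of dimer 18, or 17 may condense with itself, so that regiocontrol and chain length are lost. The fallback grows the chain in the other direction, with a dimeric electrophile and the monomeric nucleophile 15 in excess. It sets out from 17. BF3·OEt2 and 4-methylbenzenethiol (CH2Cl2, −20 °C) convert 17 into the thioether (2R,3S,4S)-5,7-bis(benzyloxy)-2-[3,4-bis(benzyloxy)phenyl]-4-[(4-methylphenyl)sulfanyl]chroman-3-yl 3,4,5-tris(benzyloxy)benzoate F7. A second portion of 17 is ionised with BF3·OEt2 at −78 °C, which should leave the C4–S bond of F7 intact, and alkylates C8 of F7 to give the (4β→8) dimer that carries the arylsulfanyl group at C4 of its lower unit, F8. AgBF4 then ionises that C4–S bond in the presence of excess 15 (CH2Cl2, −40 °C), and attack by C8 of 15 comes back to the route at 19.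

**Further compounds**

F1 | step 7 | 3-[2-bromo-4,6-bis(benzyloxy)phenyl]-1-[3,4-bis(benzyloxy)phenyl]propan-1-one | O=C(CCc1c(Br)cc(OCc2ccccc2)cc1OCc1ccccc1)c1ccc(OCc2ccccc2)c(OCc2ccccc2)c1
F2 | step 7 | 5,7-bis(benzyloxy)-2-[3,4-bis(benzyloxy)phenyl]-4H-chromene | C1=C(c2ccc(OCc3ccccc3)c(OCc3ccccc3)c2)Oc2cc(OCc3ccccc3)cc(OCc3ccccc3)c2C1
F3 | step 7 | racemic trans-5,7-bis(benzyloxy)-2-[3,4-bis(benzyloxy)phenyl]chroman-3-ol (both enantiomers written) | C1c2c(OCc5ccccc5)cc(OCc5ccccc5)cc2O[C@H](c2ccc(OCc5ccccc5)c(OCc5ccccc5)c2)[C@H]1O.C1c2c(OCc5ccccc5)cc(OCc5ccccc5)cc2O[C@@H](c2ccc(OCc5ccccc5)c(OCc5ccccc5)c2)[C@@H]1O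
F4 | step 9 | racemic cis-5,7-bis(benzyloxy)-2-[3,4-bis(benzyloxy)phenyl]chroman-3-ol (both enantiomers written) | C1c2c(OCc5ccccc5)cc(OCc5ccccc5)cc2O[C@H](c2ccc(OCc5ccccc5)c(OCc5ccccc5)c2)[C@@H]1O.C1c2c(OCc5ccccc5)cc(OCc5ccccc5)cc2O[C@@H](c2ccc(OCc5ccccc5)c(OCc5ccccc5)c2)[C@H]1O
F5 | step 9 | (2R,3R)-5,7-bis(benzyloxy)-2-[3,4-bis(benzyloxy)phenyl]chroman-3-yl (S)-2-methoxy-2-phenylacetate | C1c2c(OCc5ccccc5)cc(OCc5ccccc5)cc2O[C@H](c2ccc(OCc5ccccc5)c(OCc5ccccc5)c2)[C@@H]1OC(=O)[C@@H](OC)c1ccccc1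
F6 | step 9 | (2S,3S)-5,7-bis(benzyloxy)-2-[3,4-bis(benzyloxy)phenyl]chroman-3-yl (S)-2-methoxy-2-phenylacetate | C1c2c(OCc5ccccc5)cc(OCc5ccccc5)cc2O[C@@H](c2ccc(OCc5ccccc5)c(OCc5ccccc5)c2)[C@H]1OC(=O)[C@@H](OC)c1ccccc1
F7 | step 14 | (2R,3S,4S)-5,7-bis(benzyloxy)-2-[3,4-bis(benzyloxy)phenyl]-4-[(4-methylphenyl)sulfanyl]chroman-3-yl 3,4,5-tris(benzyloxy)benzoate | Cc6ccc(cc6)S[C@H]1c2c(OCc5ccccc5)cc(OCc5ccccc5)cc2O[C@H](c2ccc(OCc5ccccc5)c(OCc5ccccc5)c2)[C@@H]1OC(=O)c1cc(OCc5ccccc5)c(OCc5ccccc5)c(OCc5ccccc5)c1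
F8 | step 14 | tetradeca-O-benzyl epicatechin 3-O-gallate-(4β→8)-[4β-(4-methylphenyl)sulfanyl]epicatechin 3-O-gallate | O=C(O[C@@H]1[C@@H](Sc6ccc(C)cc6)c2c(OCc5ccccc5)cc(OCc5ccccc5)c([C@H]3c4c(OCc5ccccc5)cc(OCc5ccccc5)cc4O[C@H](c4ccc(OCc5ccccc5)c(OCc5ccccc5)c4)[C@@H]3OC(=O)c3cc(OCc5ccccc5)c(OCc5ccccc5)c(OCc5ccccc5)c3)c2O[C@@H]1c1ccc(OCc5ccccc5)c(OCc5ccccc5)c1)c1cc(OCc5ccccc5)c(OCc5ccccc5)c(OCc5ccccc5)c1
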